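**Retrosynthetic overview**
1. Last bond is C3–OMe: rhodium-carbenoid O–H insertion of methanol on the iodonium ylide of 4-hydroxy-pyrone 21 (new C–O bond formation).
2. The 2-pyrone, the only ring that is built, closes by O1–C2 lactonisation of 3,5-diketo ester 20, made from acid 16 and the dianion of methyl 3-oxopentanoate.
3. The (2'E)-alkene with C6/C1' comes from 2,3-dihydrofuran: iodide 10 alkylates 5-lithio-2,3-dihydrofuran, then nickel-catalysed methyl-for-oxygen exchange with retention, then oxidation to acid 16.
4. The (6'Z)-alkene comes from hydroxyl-directed iron-catalysed syn-methylmagnesiation of enynol 7; the (9'E)-alkene from zirconium-catalysed methylalumination/benzylation of diynol 4.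
5. Diynol 4 comes from but-3-yn-1-ol and propargyl bromide; the phenyl ring arrives with benzyl chloride.

Assumption: the target has no stereogenic centre, so "single enantiomer" is read as the single geometric isomer (2'E,6'Z,9'E) encoded in the SMILES.

**Route**

Step 1
Reactants: 1 but-3-yn-1-ol; 2 propargyl bromide
Product: 4 hepta-3,6-diyn-1-ol, via butynol bis-Grignard 3 (not isolated)
Conditions: EtMgBr (2.1 equiv), THF, 0 → 40 °C; CuCl (5 mol %), then 2, 45 °C; dilute aq. HCl work-up
Reagents that add atoms: none
Why: Copper-catalysed SN2 coupling of an alkynyl Grignard reagent with a propargylic bromide is the classical route to skipped 1,4-diynes, the magnesium alkoxide is a spectator, and no stereo-element is created.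

Step 2
Reactants: 4 hepta-3,6-diyn-1-ol; 5 benzyl chloride
Product: 7 (E)-6-methyl-8-phenyloct-6-en-3-yn-1-ol, via alkenylalane 6 (not isolated)
Conditions: Me3Al (3 equiv), Cp2ZrCl2 (0.25 equiv), CH2Cl2, 0 °C → rt; volatiles off; then 5, Pd(PPh3)4 (3 mol %), THF, rt; dilute aq. HCl work-up
Reagents that add atoms: trimethylaluminium, C[Al](C)C
Why: Negishi zirconium-catalysed methylalumination adds Me–Al syn and only to the terminal alkyne (methyl on the internal carbon), and the zerovalent-palladium cross-coupling of the alkenylalane with benzyl chloride goes with retention, which fixes the (E)-trisubstituted alkene (the later C9'=C10').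

Step 3
Reactants: 7 (E)-6-methyl-8-phenyloct-6-en-3-yn-1-ol
Product: 9 (3Z,6E)-4,6-dimethyl-8-phenylocta-3,6-dien-1-ol, via alkenylmagnesium chelate 8 (not isolated)
Conditions: Fe(acac)3 (20 mol %), MeMgBr (5 equiv), THF, −78 → 0 °C; dilute aq. HCl work-up
Reagents that add atoms: methylmagnesium bromide, C[Mg]Br
Why: Hydroxyl-directed iron-catalysed carbomagnesiation of a homopropargylic alcohol delivers methyl to the alkyne carbon remote from the alkoxide and magnesium to the near carbon in a syn sense (five-membered chelate), so protonation leaves the two chain carbons cis, which is the (3Z)-alkene (the later C6'=C7').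

Step 4
Reactants: 9 (3Z,6E)-4,6-dimethyl-8-phenylocta-3,6-dien-1-ol
Product: 10 (3Z,6E)-1-iodo-4,6-dimethyl-8-phenylocta-3,6-diene
Conditions: I2, PPh3, imidazole, CH2Cl2, 0 °C → rt
Reagents that add atoms: iodine, [I][I]
Why: Appel-type iodination converts the primary alcohol into the iodide by SN2 displacement of the oxyphosphonium group and leaves both trisubstituted alkenes untouched.

Step 5
Reactants: 10 (3Z,6E)-1-iodo-4,6-dimethyl-8-phenylocta-3,6-diene; 11 2,3-dihydrofuran
Product: 13 5-[(3Z,6E)-4,6-dimethyl-8-phenylocta-3,6-dien-1-yl]-2,3-dihydrofuran, via 5-lithio-2,3-dihydrofuran 12 (not isolated)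
Conditions: 11 (2 equiv), t-BuLi (1.5 equiv), THF, −78 → 0 °C; then 10, THF, −30 °C → rt; aq. NaHCO3 work-up, used crude
Reagents that add atoms: none
Why: α-Lithiation of the cyclic enol ether gives a vinyl-lithium that is alkylated by the primary homoallylic iodide (SN2), bringing in the future C6, C1', C2' and C3' without touching either alkene geometry.

Step 6
Reactants: 13 5-[(3Z,6E)-4,6-dimethyl-8-phenylocta-3,6-dien-1-yl]-2,3-dihydrofuran
Product: 14 (3E,7Z,10E)-4,8,10-trimethyl-12-phenyldodeca-3,7,10-trien-1-ol
Conditions: MeMgBr (4 equiv), NiCl2(PPh3)2 (5 mol %), toluene, 80 °C; dilute aq. HCl work-up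
Reagents that add atoms: methylmagnesium bromide, C[Mg]Br
Why: Wenkert-type nickel-catalysed Kumada coupling: zerovalent nickel inserts into the enol-ether C–O bond and methyl replaces oxygen with retention, so methyl ends cis to the CH2CH2OH arm and the long chain trans, giving the (3E)-alkene (the later C2'=C3').

Step 7
Reactants: 14 (3E,7Z,10E)-4,8,10-trimethyl-12-phenyldodeca-3,7,10-trien-1-ol
Product: 16 (3E,7Z,10E)-4,8,10-trimethyl-12-phenyldodeca-3,7,10-trienoic acid, via trienal 15 (not isolated)
Conditions: TEMPO (20 mol %), PhI(OAc)2 (2.2 equiv), MeCN/H2O 1:1, rt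
Reagents that add atoms: water, O
Why: TEMPO/PhI(OAc)2 oxoammonium oxidation takes the primary alcohol through the aldehyde hydrate to the acid under near-neutral conditions, so the β,γ-alkene does not move into conjugation and the skipped triene is not attacked.

Step 8
Reactants: 16 (3E,7Z,10E)-4,8,10-trimethyl-12-phenyldodeca-3,7,10-trienoic acid; 17 methyl 3-oxopentanoate
Product: 21 4-hydroxy-5-methyl-6-[(2E,6Z,9E)-3,7,9-trimethyl-11-phenylundeca-2,6,9-trien-1-yl]-2H-pyran-2-one, via acyl imidazolide 18 (not isolated), via ketoester dianion 19 (not isolated), via diketoester 20 (not isolated)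
Conditions: 16, 1,1'-carbonyldiimidazole (1.1 equiv), THF, rt; separately 17 (3 equiv), NaH, then n-BuLi, THF, 0 °C; combine at −78 → 0 °C; AcOH; then DBU (5 equiv), 60 °C; dilute aq. HCl work-up
Reagents that add atoms: none
Why: Weiler-type Claisen acylation of the β-keto ester dianion at its γ-carbon by the acyl imidazolide gives the 3,5-diketo ester, and DBU-induced lactonisation (the C5 enol oxygen attacks the ester carbonyl, forming O1–C2 with loss of methanol) closes the 4-hydroxy-2-pyrone ring.

Step 9
Reactants: 21 4-hydroxy-5-methyl-6-[(2E,6Z,9E)-3,7,9-trimethyl-11-phenylundeca-2,6,9-trien-1-yl]-2H-pyran-2-one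
Product: 23 lehualide A (4-hydroxy-3-methoxy-5-methyl-6-[(2E,6Z,9E)-3,7,9-trimethyl-11-phenylundeca-2,6,9-trien-1-yl]-2H-pyran-2-one), via iodonium ylide 22 (not isolated)
Conditions: PhI(OAc)2 (1.05 equiv), MeOH, 0 °C → rt; then Rh2(OAc)4 (2 mol %), 40 °C
Reagents that add atoms: methanol, CO
Why: Proposed new method: one-pot C3–H methoxylation through a trivalent-iodine ylide, in which the acidic 4-hydroxy-pyrone (far more nucleophilic at C3 than the three trisubstituted alkenes) condenses with PhI(OAc)2 to iodonium ylide 22, Rh2(OAc)4 expels iodobenzene to give an electrophilic acceptor/acceptor rhodium carbenoid at C3, solvent methanol attacks it to an oxonium ylide, and a 1,2-proton shift plus enolisation gives the 3-methoxy-4-hydroxy-pyrone; the closest known reaction type is rhodium-catalysed O–H insertion of cyclic 2-diazo-1,3-dicarbonyl compounds into alcohols together with carbene transfer from iodonium ylides of cyclic 1,3-diones, which to the best of my knowledge has not been shown for a 4-hydroxy-2-pyrone ylide in methanol or beside a polyene chain.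

**Compound list**
1 | but-3-yn-1-ol | OCCC#C | starting material
2 | propargyl bromide (3-bromoprop-1-yne) | BrCC#C | starting material
3 | bromomagnesium 4-(bromomagnesio)but-3-yn-1-olate (butynol bis-Grignard) | Br[Mg]OCCC#C[Mg]Br | intermediate (not isolated)
4 | hepta-3,6-diyn-1-ol | OCCC#CCC#C | intermediate
5 | benzyl chloride | ClCc1ccccc1 | starting material
6 | dimethylaluminium (E)-7-(dimethylalumanyl)-6-methylhept-6-en-3-yn-1-olate (alkenylalane) | C[Al](C)/C=C(\C)CC#CCCO[Al](C)C | intermediate (not isolated)
7 | (E)-6-methyl-8-phenyloct-6-en-3-yn-1-ol | OCCC#CC/C(C)=C/Cc1ccccc1 | intermediate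
8 | bromomagnesium (3E,6E)-3-(bromomagnesio)-4,6-dimethyl-8-phenylocta-3,6-dien-1-olate (alkenylmagnesium chelate; methyl and magnesium cis) | Br[Mg]OCC/C([Mg]Br)=C(/C)C/C(C)=C/Cc1ccccc1 | intermediate (not isolated)
9 | (3Z,6E)-4,6-dimethyl-8-phenylocta-3,6-dien-1-ol | OCC/C=C(/C)C/C(C)=C/Cc1ccccc1 | intermediate
10 | (3Z,6E)-1-iodo-4,6-dimethyl-8-phenylocta-3,6-diene | ICC/C=C(/C)C/C(C)=C/Cc1ccccc1 | intermediate
11 | 2,3-dihydrofuran | C1CC=CO1 | starting material
12 | 5-lithio-2,3-dihydrofuran | [Li]C1=CCCO1 | intermediate (not isolated)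
13 | 5-[(3Z,6E)-4,6-dimethyl-8-phenylocta-3,6-dien-1-yl]-2,3-dihydrofuran | C1CC=C(O1)CC/C=C(/C)C/C(C)=C/Cc2ccccc2 | intermediate
14 | (3E,7Z,10E)-4,8,10-trimethyl-12-phenyldodeca-3,7,10-trien-1-ol | OCC/C=C(\C)CC/C=C(/C)C/C(C)=C/Cc1ccccc1 | intermediate
15 | (3E,7Z,10E)-4,8,10-trimethyl-12-phenyldodeca-3,7,10-trienal | O=CC/C=C(\C)CC/C=C(/C)C/C(C)=C/Cc1ccccc1 | intermediate (not isolated)
16 | (3E,7Z,10E)-4,8,10-trimethyl-12-phenyldodeca-3,7,10-trienoic acid | OC(=O)C/C=C(\C)CC/C=C(/C)C/C(C)=C/Cc1ccccc1 | intermediate
17 | methyl 3-oxopentanoate | CCC(=O)CC(=O)OC | starting material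
18 | 1-[(3E,7Z,10E)-4,8,10-trimethyl-12-phenyldodeca-3,7,10-trienoyl]imidazole | O=C(C/C=C(\C)CC/C=C(/C)C/C(C)=C/Cc1ccccc1)n1ccnc1 | intermediate (not isolated)
19 | sodium lithium dianion of methyl 3-oxopentanoate | [Na+].[Li+].COC([O-])=CC([O-])=CC | intermediate (not isolated)
20 | methyl (7E,11Z,14E)-4,8,12,14-tetramethyl-3,5-dioxo-16-phenylhexadeca-7,11,14-trienoate (C4 epimers/enol tautomers) | COC(=O)CC(=O)C(C)C(=O)C/C=C(\C)CC/C=C(/C)C/C(C)=C/Cc1ccccc1 | intermediate (not isolated)
21 | 4-hydroxy-5-methyl-6-[(2E,6Z,9E)-3,7,9-trimethyl-11-phenylundeca-2,6,9-trien-1-yl]-2H-pyran-2-one | Cc1c(O)cc(=O)oc1C/C=C(\C)CC/C=C(/C)C/C(C)=C/Cc2ccccc2 | intermediate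
22 | 5-methyl-2-oxo-3-(phenyliodonio)-6-[(2E,6Z,9E)-3,7,9-trimethyl-11-phenylundeca-2,6,9-trien-1-yl]-2H-pyran-4-olate (iodonium ylide) | CC1=C(C/C=C(\C)CC/C=C(/C)C/C(C)=C/Cc2ccccc2)OC(=O)C([I+]c2ccccc2)=C1[O-] | intermediate (not isolated)
23 | lehualide A | COc1c(O)c(C)c(C/C=C(\C)CC/C=C(/C)C/C(C)=C/Cc2ccccc2)oc1=O | target

**Step count and risks**

Total step count: 9. Longest linear sequence: 9 steps, fully linear from but-3-yn-1-ol 1.

The three steps most likely to fail, each with a fallback that changes the approach: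

Step 2 is at risk because the methylalumination must pick the terminal alkyne of a skipped diynol beside a free alkoxide, and the alane must then be benzylated in the same flask. The fallback sets out from but-3-yn-1-ol 1 and returns at enynol 7; it builds the trisubstituted alkene first and the skipped enyne second. Commercial (3-methylbut-2-en-1-yl)benzene is oxidised at the (E)-methyl group with SeO2 (cat.)/t-BuOOH in CH2Cl2, with NaBH4 treatment to return any enal, giving (E)-2-methyl-4-phenylbut-2-en-1-ol F1. PBr3 in Et2O at 0 °C gives [(E)-4-bromo-3-methylbut-2-en-1-yl]benzene F2. Copper-mediated alkynylation of F2 with 1 (CuI, K2CO3, Bu4NBr, DMF, rt) then gives 7; the diynol 4 is no longer needed.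

Step 8 is at risk because the acyl imidazolide 18 carries acidic allylic α-protons, so the strongly basic dianion 19 may enolise it instead of adding, and the one-flask lactonisation must not move the C2'=C3' alkene into conjugation. The fallback sets out from trienol 14 and returns at diketoester 20; it replaces the Claisen acylation by an aldol/oxidation sequence. Dess–Martin periodinane (NaHCO3-buffered, CH2Cl2) gives trienal 15, isolated this time. Addition of 15 to dianion 19 at −78 °C gives methyl (7E,11Z,14E)-5-hydroxy-4,8,12,14-tetramethyl-3-oxo-16-phenylhexadeca-7,11,14-trienoate F3 (diastereomers, inconsequential). A second Dess–Martin oxidation gives 20, which is closed with DBU to 21 as in step 8.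

Step 9 is the proposed new reaction. Its risks are protodeiodination of ylide 22 back to 21, thermal aryl migration of the ylide, and carbenoid attack on an alkene of another molecule. The fallback uses known chemistry only, sets out from acid 16 (as its imidazolide 18) and returns at target 23; the methoxy group is carried in from the start. Methyl methoxyacetate (2 equiv) is deprotonated with LiHMDS in THF at −78 °C and acylated with propionyl chloride (crossed Claisen) to methyl 2-methoxy-3-oxopentanoate F4. NaH and then n-BuLi give the sodium lithium dianion of methyl 2-methoxy-3-oxopentanoate F5. γ-Acylation of F5 by 18 gives methyl (7E,11Z,14E)-2-methoxy-4,8,12,14-tetramethyl-3,5-dioxo-16-phenylhexadeca-7,11,14-trienoate F6, and DBU lactonisation of F6 gives 23 directly.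

**Further compounds**
F1 | step 2 | (E)-2-methyl-4-phenylbut-2-en-1-ol | OC/C(C)=C/Cc1ccccc1
F2 | step 2 | [(E)-4-bromo-3-methylbut-2-en-1-yl]benzene | BrC/C(C)=C/Cc1ccccc1
F3 | step 8 | methyl (7E,11Z,14E)-5-hydroxy-4,8,12,14-tetramethyl-3-oxo-16-phenylhexadeca-7,11,14-trienoate | COC(=O)CC(=O)C(C)C(O)C/C=C(\C)CC/C=C(/C)C/C(C)=C/Cc1ccccc1
F4 | step 9 | methyl 2-methoxy-3-oxopentanoate | CCC(=O)C(OC)C(=O)OC
F5 | step 9 | sodium lithium dianion of methyl 2-methoxy-3-oxopentanoate | [Na+].[Li+].COC([O-])=C(OC)C([O-])=CC
F6 | step 9 | methyl (7E,11Z,14E)-2-methoxy-4,8,12,14-tetramethyl-3,5-dioxo-16-phenylhexadeca-7,11,14-trienoate | COC(=O)C(OC)C(=O)C(C)C(=O)C/C=C(\C)CC/C=C(/C)C/C(C)=C/Cc1ccccc1
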